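(The numbers in the tables come from a simulation from invented constants; noise was put on by code.)

I divided the rates. You asked for a quick number and guessed that the enzyme dies while it works, so I set the fractional fall of [starting material] per minute over the enzyme lost per minute. Time drops out of that ratio, and what stays is the reach: the ln([starting material] charged / [starting material]) that one µM of enzyme buys before it is spent.

| flask | starting material | second substrate | enzyme | remark |
|---|---|---|---|---|
| Thursday's | 0.20 M | 0.10 M | 15 µM | run made earlier |
| Monday's | 0.20 M | 0.10 M | 22 µM | run made earlier |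
| Wednesday's | 0.20 M | 0.15 M | 30 µM | run made earlier |
| flask | 0.20 M | 0.100 M | 30 µM |  |

| run | time / min | target / % | starting material / % |
|---|---|---|---|
| Thursday's | 1.00 | 4.8 | 94.9 |
| Thursday's | 2.00 | 10.8 | 89.2 |
| Thursday's | 3.00 | 16.3 | 84.1 |
| Thursday's | 4.00 | 23.2 | 78.7 |
| Thursday's | 5.00 | 24.8 | 78.1 |
| Thursday's | 6.00 | 26.6 | 72.7 |
| Monday's | 1.00 | 9.4 | 93.4 |
| Monday's | 2.00 | 15.5 | 83.7 |
| Monday's | 3.00 | 24.5 | 73.4 |
| Monday's | 4.00 | 31.7 | 68.9 |
| Monday's | 5.00 | 34.3 | 66.0 |
| Monday's | 6.00 | 37.2 | 61.9 |
| Wednesday's | 1.33 | 12.9 | 89.0 |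
| Wednesday's | 2.50 | 27.0 | 71.8 |
| Wednesday's | 4.00 | 39.1 | 60.7 |
| Wednesday's | 5.00 | 43.9 | 56.5 |
| Wednesday's | 6.00 | 46.6 | 52.0 |

(each reading ± 1 percentage point)

- apparent order in second substrate when 50% of the starting material are converted (percent change of the rate of making target for one percent more second substrate charged)
- factor on the rate of making target when 50% of the starting material are converted if enzyme is charged twice over

- the numbers in the tables scatter with a standard deviation of 1 percentage point

Per µM charged, that logarithm read 0.0213 µM⁻¹ on Thursday's run, 0.0218 µM⁻¹ on Monday's and 0.0218 µM⁻¹ on Wednesday's at 6.00 min, although Wednesday's had 0.15 M of second substrate, so I put the order at zero within the scatter. Monday's run read 0.00809 µM⁻¹ at 2.00 min and 0.0169 µM⁻¹ at 4.00 min. The second gain was 0.551 of the first, and summing such gains gave a reach of 0.0278 µM⁻¹. On the flask's 30 µM that made 0.833, so I reckoned that at 50% conversion 16.8% of the enzyme charged to the flask would be unspent. Taking the rate as following unspent enzyme, doubling the charge gave me a factor of 6.95.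

The forecast said 0.3 for the order, where I said zero, and 5 for the factor, less than mine, holding that “Percent/enzyme is roughly a function of time alone”.

The simulation gave an order of 2.7 × 10⁻⁵ and a factor of 14.0.

    starting material + enzyme ⇌ complex A (K = 4.10 L mol⁻¹, k = 23000 L mol⁻¹ s⁻¹)
    complex A → enzyme + target (k = 58.0 s⁻¹)
    second substrate + enzyme ⇌ complex B (K = 55.0 L mol⁻¹, k = 13000 L mol⁻¹ s⁻¹)
    complex B → enzyme + second product (k = 110 s⁻¹)
    enzyme → spent catalyst (k = 0.00940 s⁻¹)

At 5.00 min the flask made target 2750 times faster than it lost enzyme, which per [starting material] of that moment is 0.0250 µM⁻¹, beside my reach of 0.0278 µM⁻¹. At 100 min, with 100% of the catalyst spent, the flask held 47.2% of its starting material, where my reach leaves 43.4% and the flask's ratio 47.2%, and for the doubled charge that ratio gives 13.9 beside the simulation's factor of 14.0.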